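Retrosynthesis: the two benzyl ethers go last; ring B is then opened at C8a–O1, which leaves a 3,3-diarylpropanoic acid; this is cut at the C4–ring C bond (conjugate arylation), at C4a–C4 (Heck reaction) and at the C8–acyl bond (acylation of resorcinol).
Enabling feature: O1 sits on C8a, between C4a (para to the C7 hydroxyl) and the acyl-bearing C8. Oxidation of the C7 phenol lets the side-chain carboxyl group capture C4a, and in the resulting dienone C8a is the β-carbon of an enone activated by both the C7 carbonyl and the C8 acyl group, so oxygen can be passed from C4a to C8a by addition and elimination.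
Forward order: ring A (the benzo ring) is acylated, benzylated and brominated; the three-carbon chain is attached by Heck reaction and ring C (the 4-oxyphenyl group) by rhodium-catalysed arylation; ring B (the lactone) closes last, and debenzylation ends the route.
Stereochemistry: the only stereocentre, C4 (S), is set by the (R)-BINAP/rhodium-catalysed 1,4-addition of the ring C boronic acid to the (E)-cinnamate and is a spectator afterwards.

Key step: step 7

Assumption: the Rh/BINAP arylation is taken to follow the usual facial preference for (E)-enoates ((S)-BINAP gives (R)-3-arylbutanoates from crotonates), which corresponds to (R)-BINAP for the (S)-adduct here; if the sense proves opposite, the other ligand enantiomer is used.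

Step 1
Reactants: 1 resorcinol; 2 3-phenylpropanoic acid
Product: 3 1-(2,4-dihydroxyphenyl)-3-phenylpropan-1-one
Conditions: BF3·OEt2 (neat), 85 °C; aq. NaOAc work-up
Reagents that add atoms: none
Why: Friedel–Crafts acylation with the BF3-activated carboxylic acid takes place at C4 of resorcinol, ortho to one hydroxyl and para to the other, and stops after one acylation because the chelated ketone deactivates the ring.

Step 2
Reactants: 3 1-(2,4-dihydroxyphenyl)-3-phenylpropan-1-one
Product: 4 1-[4-(benzyloxy)-2-hydroxyphenyl]-3-phenylpropan-1-one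
Conditions: BnBr, K2CO3, acetone, reflux
Reagents that add atoms: benzyl bromide, BrCc1ccccc1
Why: Williamson etherification is selective for the C4 hydroxyl, since the C2 hydroxyl is hydrogen-bonded to the ketone and much less nucleophilic under carbonate conditions.

Step 3
Reactants: 4 1-[4-(benzyloxy)-2-hydroxyphenyl]-3-phenylpropan-1-one
Product: 5 1-[4-(benzyloxy)-5-bromo-2-hydroxyphenyl]-3-phenylpropan-1-one
Conditions: NBS, NH4OAc (cat.), MeCN, 0 °C to rt
Reagents that add atoms: N-bromosuccinimide, O=C1CCC(=O)N1Br
Why: Electrophilic aromatic bromination should go to C5, para to the free phenol and ortho to the benzyloxy group, the alternative C3 being flanked by two oxygen substituents.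

Step 4
Reactants: 5 1-[4-(benzyloxy)-5-bromo-2-hydroxyphenyl]-3-phenylpropan-1-one; 6 methyl acrylate
Product: 7 methyl (E)-3-[2-(benzyloxy)-4-hydroxy-5-(3-phenylpropanoyl)phenyl]prop-2-enoate
Conditions: Pd(OAc)2 (5 mol%), P(o-tol)3, Et3N, DMF, 100 °C
Reagents that add atoms: none
Why: Mizoroki–Heck reaction (zerovalent palladium formed in the flask; oxidative addition, syn insertion, syn β-hydride elimination) gives the (E)-cinnamate and tolerates the free phenol and the ketone.

Step 5
Reactants: 7 methyl (E)-3-[2-(benzyloxy)-4-hydroxy-5-(3-phenylpropanoyl)phenyl]prop-2-enoate; 8 4-(benzyloxy)phenylboronic acid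
Product: 9 methyl (S)-3-[4-(benzyloxy)phenyl]-3-[2-(benzyloxy)-4-hydroxy-5-(3-phenylpropanoyl)phenyl]propanoate
Conditions: Rh(acac)(C2H4)2 (3 mol%), (R)-BINAP, dioxane/H2O 10:1, 100 °C
Reagents that add atoms: none
Why: Hayashi–Miyaura reaction: the aryl group passes from boron to monovalent rhodium, the (R)-BINAP complex inserts the (E)-enoate on one alkene face only and protonolysis of the oxa-π-allyl rhodium species frees the ester, so the ligand sets C4 as S.

Step 6
Reactants: 9 methyl (S)-3-[4-(benzyloxy)phenyl]-3-[2-(benzyloxy)-4-hydroxy-5-(3-phenylpropanoyl)phenyl]propanoate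
Product: 10 (S)-3-[4-(benzyloxy)phenyl]-3-[2-(benzyloxy)-4-hydroxy-5-(3-phenylpropanoyl)phenyl]propanoic acid
Conditions: LiOH, THF/MeOH/H2O, rt; then 1 M HCl
Reagents that add atoms: lithium hydroxide, [Li+].[OH-]
Why: Saponification of the methyl ester; C4 is β to the carboxyl group and bears no acidic hydrogen, so its configuration is kept.

Step 7
Reactants: 10 (S)-3-[4-(benzyloxy)phenyl]-3-[2-(benzyloxy)-4-hydroxy-5-(3-phenylpropanoyl)phenyl]propanoic acid
Product: 14 (S)-5-(benzyloxy)-4-[4-(benzyloxy)phenyl]-7-hydroxy-8-(3-phenylpropanoyl)chroman-2-one, via spirolactone dienone 11 (not isolated), via para-quinol acid 12 (not isolated), via hydroxy lactone adduct 13 (not isolated)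
Conditions: PhI(OAc)2, MeCN, 0 °C; then aq. NaHCO3, 0 °C to rt; then CF3CO2H, rt
Reagents that add atoms: water, O
Why: Proposed new method: PhI(OAc)2 (trivalent iodine) turns the C7 phenol of 10 into a phenoxenium equivalent that the tethered carboxyl group captures at the para carbon C4a (5-exo spiro closure, the known oxidative spirolactonisation of 3-(4-hydroxyaryl)propanoic acids), and in dienone 11 the C7 carbonyl and the C8 acyl group together make C8a the β-carbon of an alkylidene 1,3-diketone. An acid-induced 1,2-shift is deliberately avoided, because spirolactones of this type rearrange with migration of carbon (they give 6-hydroxy-3,4-dihydrocoumarins), which here would carry C4 to C8a; the oxygen is relayed instead by addition and elimination: bicarbonate opens the lactone to the para-quinol acid 12, its carboxylate closes ring B on C8a by a 6-exo-trig oxa-Michael addition (13), and acid then expels the C4a hydroxyl as water while loss of the C8a proton restores the arene. The closest known reaction types are the spirolactonisation, lactone opening and intramolecular hetero-Michael cascade used on tyrosine-derived spirolactones and the dehydrative re-aromatisation of para-quinol Michael adducts to meta-functionalised phenols; what is new is their use to move a carboxyl oxygen from C4a to C8a. No stereocentre is formed in 14, the centres at C4a, C8 and C8a of 11 to 13 being lost on aromatisation, and C4 from step 5 is a spectator that is neither deprotonated nor ionised. The step needs oxygen and not C4 on C8a, which is secured by making the C8a–O bond under basic conditions before acid is added, and it needs C8a and not C5, which is secured by the double activation of C8a through the C8 acyl group and by the benzyloxy group on C5, a vinylogous ester carbon without hydrogen.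

Step 8
Reactants: 14 (S)-5-(benzyloxy)-4-[4-(benzyloxy)phenyl]-7-hydroxy-8-(3-phenylpropanoyl)chroman-2-one
Product: 15 (S)-5,7-dihydroxy-4-(4-hydroxyphenyl)-8-(3-phenylpropanoyl)chroman-2-one
Conditions: H2 (1 atm), 10% Pd/C, EtOAc, rt
Reagents that add atoms: none
Why: Catalytic hydrogenolysis cleaves both aryl benzyl ethers, while the lactone, the hydrogen-bonded aryl ketone and C4, which carries no heteroatom, are left alone under these neutral conditions.

Compound list
1 | resorcinol | Oc1cccc(O)c1 | starting material
2 | 3-phenylpropanoic acid | OC(=O)CCc1ccccc1 | starting material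
3 | 1-(2,4-dihydroxyphenyl)-3-phenylpropan-1-one | O=C(CCc1ccccc1)c1ccc(O)cc1O | intermediate
4 | 1-[4-(benzyloxy)-2-hydroxyphenyl]-3-phenylpropan-1-one | O=C(CCc1ccccc1)c1ccc(OCc2ccccc2)cc1O | intermediate
5 | 1-[4-(benzyloxy)-5-bromo-2-hydroxyphenyl]-3-phenylpropan-1-one | O=C(CCc1ccccc1)c1cc(Br)c(OCc2ccccc2)cc1O | intermediate
6 | methyl acrylate | C=CC(=O)OC | starting material
7 | methyl (E)-3-[2-(benzyloxy)-4-hydroxy-5-(3-phenylpropanoyl)phenyl]prop-2-enoate | COC(=O)/C=C/c1cc(C(=O)CCc2ccccc2)c(O)cc1OCc1ccccc1 | intermediate
8 | 4-(benzyloxy)phenylboronic acid | OB(O)c1ccc(OCc2ccccc2)cc1 | starting material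
9 | methyl (S)-3-[4-(benzyloxy)phenyl]-3-[2-(benzyloxy)-4-hydroxy-5-(3-phenylpropanoyl)phenyl]propanoate | COC(=O)C[C@@H](c1ccc(OCc2ccccc2)cc1)c1cc(C(=O)CCc2ccccc2)c(O)cc1OCc1ccccc1 | intermediate
10 | (S)-3-[4-(benzyloxy)phenyl]-3-[2-(benzyloxy)-4-hydroxy-5-(3-phenylpropanoyl)phenyl]propanoic acid | OC(=O)C[C@@H](c1ccc(OCc2ccccc2)cc1)c1cc(C(=O)CCc2ccccc2)c(O)cc1OCc1ccccc1 | intermediate
11 | (4S)-6-(benzyloxy)-4-[4-(benzyloxy)phenyl]-9-(3-phenylpropanoyl)-1-oxaspiro[4.5]deca-6,9-diene-2,8-dione, both configurations at the spiro carbon, formed in the flask in step 7 | O=C1C[C@@H](c2ccc(OCc3ccccc3)cc2)C2(O1)C=C(C(=O)CCc1ccccc1)C(=O)C=C2OCc1ccccc1 | intermediate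
12 | (S)-3-[4-(benzyloxy)phenyl]-3-[2-(benzyloxy)-1-hydroxy-4-oxo-5-(3-phenylpropanoyl)cyclohexa-2,5-dien-1-yl]propanoic acid, both configurations at the carbinol carbon, formed in the flask in step 7 | OC(=O)C[C@@H](c1ccc(OCc2ccccc2)cc1)C1(O)C=C(C(=O)CCc2ccccc2)C(=O)C=C1OCc1ccccc1 | intermediate
13 | (4S)-5-(benzyloxy)-4-[4-(benzyloxy)phenyl]-4a-hydroxy-8-(3-phenylpropanoyl)-4a,8a-dihydrochromane-2,7(8H)-dione, cis ring fusion expected, C4a, C8 and C8a unassigned, keto form drawn, formed in the flask in step 7 | O=C1C[C@@H](c2ccc(OCc3ccccc3)cc2)C2(O)C(OCc3ccccc3)=CC(=O)C(C(=O)CCc3ccccc3)C2O1 | intermediate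
14 | (S)-5-(benzyloxy)-4-[4-(benzyloxy)phenyl]-7-hydroxy-8-(3-phenylpropanoyl)chroman-2-one | O=C1C[C@@H](c2ccc(OCc3ccccc3)cc2)c2c(OCc3ccccc3)cc(O)c(C(=O)CCc3ccccc3)c2O1 | intermediate
15 | (S)-5,7-dihydroxy-4-(4-hydroxyphenyl)-8-(3-phenylpropanoyl)chroman-2-one | O=C1C[C@@H](c2ccc(O)cc2)c2c(O)cc(O)c(C(=O)CCc3ccccc3)c2O1 | target

Total step count: 8. Longest linear sequence: 8 steps (from resorcinol 1 to 15).

Steps most likely to fail

Step 7. Three processes may spoil it. The oxidised phenol may lose the doubly benzylic hydrogen on C4 (quinone methide formation, which would erase the stereocentre) instead of being captured at C4a. The lactone may open too slowly, so that on acidification a 1,2-shift of C4 to C8a takes over. The acyl dienone may be cleaved hydrolytically in base.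

The fallback gives up the oxidative C–O bond formation and brings the C8a oxygen in with the arene. It sets out from 3-phenylpropanoic acid 2 and comes back at 14.
- Acid 2 acylates phloroglucinol (Oc1cc(O)cc(O)c1; BF3·OEt2, as in step 1) to 1-(2,4,6-trihydroxyphenyl)-3-phenylpropan-1-one F1.
- Benzylation of the non-chelated para hydroxyl (BnBr, 1 equiv, K2CO3, DMF) gives 1-[4-(benzyloxy)-2,6-dihydroxyphenyl]-3-phenylpropan-1-one F2.
- Iminium-catalysed asymmetric Friedel–Crafts alkylation of F2 with (E)-3-[4-(benzyloxy)phenyl]prop-2-enal (O=C/C=C/c1ccc(OCc2ccccc2)cc1) uses (S)-2-[diphenyl(trimethylsilyloxy)methyl]pyrrolidine and PhCO2H in toluene. The catalyst enantiomer is chosen by analogy with malonate additions to cinnamaldehyde. Hemiacetal closure onto the neighbouring free hydroxyl should then give (4S)-5-(benzyloxy)-4-[4-(benzyloxy)phenyl]-8-(3-phenylpropanoyl)chromane-2,7-diol F3.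
- Oxidation of the lactol (pyridinium chlorochromate, [C5H5NH][CrO3Cl], CH2Cl2) returns to 14.

The regiochemistry is fixed because the two free ring positions of F2 are equivalent and only one oxygen ortho to the new chain is unprotected.

Step 5. Insertion into the electron-rich, ortho-substituted cinnamate may be slow, the 2-acylphenol may hold rhodium as an acetylacetonate-like chelate, protodeboronation may outrun addition, or facial selectivity may be insufficient.

The fallback takes the configuration from a resolution. It sets out from cinnamate 7 and comes back at 10.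
- The arylation with 8 is run without a chiral ligand, using the far more active [Rh(OH)(cod)]2 (dioxane/H2O, 60 °C), to give racemic methyl 3-[4-(benzyloxy)phenyl]-3-[2-(benzyloxy)-4-hydroxy-5-(3-phenylpropanoyl)phenyl]propanoate F4.
- Saponification as in step 6 gives racemic 3-[4-(benzyloxy)phenyl]-3-[2-(benzyloxy)-4-hydroxy-5-(3-phenylpropanoyl)phenyl]propanoic acid F5.
- Crystallisation with 1-phenylethylamine should separate the 1-phenylethylammonium salt of the (S)-acid F6, the amine enantiomer that crystallises with this acid being chosen by trial.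
- Acidification returns to 10.

Step 3. Bromination may occur at C3 between the two oxygen substituents, a second bromine may enter, or the ketone may be brominated at its α-carbon.

The fallback brings the halogen in with the arene. It sets out from acid 2 and comes back at 5.
- Acid 2 and commercial 4-bromoresorcinol (Oc1ccc(Br)c(O)c1) are joined by BF3·OEt2-mediated acylation as in step 1, which should give 1-(5-bromo-2,4-dihydroxyphenyl)-3-phenylpropan-1-one F7.
- Benzylation of the non-chelated hydroxyl as in step 2 returns to 5.

Further compounds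
F1 | step 7 | 1-(2,4,6-trihydroxyphenyl)-3-phenylpropan-1-one | O=C(CCc1ccccc1)c1c(O)cc(O)cc1O
F2 | step 7 | 1-[4-(benzyloxy)-2,6-dihydroxyphenyl]-3-phenylpropan-1-one | O=C(CCc1ccccc1)c1c(O)cc(OCc2ccccc2)cc1O
F3 | step 7 | (4S)-5-(benzyloxy)-4-[4-(benzyloxy)phenyl]-8-(3-phenylpropanoyl)chromane-2,7-diol (lactol, both anomers) | OC1C[C@@H](c2ccc(OCc3ccccc3)cc2)c2c(OCc3ccccc3)cc(O)c(C(=O)CCc3ccccc3)c2O1
F4 | step 5 | racemic methyl 3-[4-(benzyloxy)phenyl]-3-[2-(benzyloxy)-4-hydroxy-5-(3-phenylpropanoyl)phenyl]propanoate | COC(=O)CC(c1ccc(OCc2ccccc2)cc1)c1cc(C(=O)CCc2ccccc2)c(O)cc1OCc1ccccc1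
F5 | step 5 | racemic 3-[4-(benzyloxy)phenyl]-3-[2-(benzyloxy)-4-hydroxy-5-(3-phenylpropanoyl)phenyl]propanoic acid | OC(=O)CC(c1ccc(OCc2ccccc2)cc1)c1cc(C(=O)CCc2ccccc2)c(O)cc1OCc1ccccc1
F6 | step 5 | 1-phenylethylammonium (S)-3-[4-(benzyloxy)phenyl]-3-[2-(benzyloxy)-4-hydroxy-5-(3-phenylpropanoyl)phenyl]propanoate (one amine enantiomer, its configuration not encoded in the SMILES) | [O-]C(=O)C[C@@H](c1ccc(OCc2ccccc2)cc1)c1cc(C(=O)CCc2ccccc2)c(O)cc1OCc1ccccc1.CC([NH3+])c1ccccc1
F7 | step 3 | 1-(5-bromo-2,4-dihydroxyphenyl)-3-phenylpropan-1-one | O=C(CCc1ccccc1)c1cc(Br)c(O)cc1O
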